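## Analysis of the target

6-Hydroxyluteolin 7-sulfate (26) is a flavone: benzene ring A is fused to 4-pyranone ring C, and C2 carries catechol ring B. It has no stereocentre, so the whole problem is regiochemistry on ring A, which is substituted everywhere except C8 (carbon at C4a, oxygen at C5, C6, C7 and C8a). Of the five phenolic oxygens exactly one, O7, is a sulfate monoester. The aryl sulfate is lost under acid and turns every intermediate that carries it into a salt, and the 5,6- and 3′,4′-diols are air-sensitive once free. The sulfate must therefore go on late, and the phenols must be unveiled last under neutral, reductive conditions. The hard part is telling O7 from its neighbour O6: O5 is set apart by its hydrogen bond to the C4 carbonyl, but O6 and O7 are adjacent, unchelated and similar in acidity. The strategy rests on the unit O7–C7–C8(H)–C8a–O1, a resorcinol with an unsubstituted carbon between its oxygens. That pattern arises when a ketene carbonyl (which ends as a free phenol) is joined to the CH terminus of an ynol ether (whose oxygen stays protected), so building ring A this way delivers O7 as the only free hydroxyl.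

## Retrosynthetic reasoning

**O–benzyl and O7–S bonds.** 26 is traced to its tetrabenzyl ether 25 (sodium salt), because hydrogenolysis is the one global deprotection that should leave an aryl sulfate and the pyranone intact. 25 comes from flavone 24 by sulfation. This order requires 24 to have O7 as its only free hydroxyl, and everything earlier is designed to deliver that.

**O1–C2 (ring C).** Cutting here leads to the 2′-hydroxychalcone 22. Its oxidative cyclization, through flavanone 23, is dependable, and the cut keeps C4, C3, C2 and ring B as one three-carbon arm on C4a. The forward reaction must close O1–C2 and introduce C2=C3 without attacking the electron-rich C8 position.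

**Enone as a transposed propargylic alcohol.** 22 comes from 21 by freeing O1, 21 from 20 by a Meyer–Schuster 1,3-shift of oxygen from C2 to C4, and 20 from 19 by unmasking the carbinol. No C–C bond is cut. The gain is that the arm on C4a becomes an alkyne, which is slim and should be inert in a thermal ring synthesis. O1 must stay silylated until the shift is over, or it would add to the alkyne.

**Ring A (C7–C8, C4a–C8a, C6–C7).** 19 is split into cyclobutenone 11 (C4a, C5, C6, C7 with O5, O6 and the alkynyl arm) and siloxyalkyne 14 (C8, C8a, O1). This is the cut that solves the O6/O7 problem, because the carbonyl oxygen of 11 becomes O7 and is the only oxygen that emerges unprotected. The forward reaction is a cascade through 15, 16, 17 and 18; it must set the orientation of the two partners and close the six-membered ring with the correct arm.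

**Siloxyalkyne.** 14 comes from ester 12 through ynolate 13 by O-silylation. A bulky silyl group is needed so that silicon goes to oxygen and the ynol ether survives heating.

**C6–H and O6–benzyl.** 11 comes from alcohol 10 by O-benzylation, and 10 from dione 9 by delivery of one hydride to the carbonyl next to the benzyloxy-bearing carbon. Benzyl is chosen for O6 because it cannot migrate to O7 and leaves in the final hydrogenolysis.

**C4a–alkyne bond.** 9 comes from squarate 2 and alkyne 5 by addition of acetylide 6 and loss of one benzyloxy group, through 7 and 8. The surviving benzyloxy group is O5.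

**Starting materials.** 2 is the dibenzyl ester of squaric acid 1. 5 is the silyl ether of carbinol 4, made by ethynylation of aldehyde 3.

## Alternatives that were turned down

**Alternative 1:** Ring A is cut at C4a–C5 and C8–C8a. The forward key step is a (4+2) cycloaddition of 2-(benzyloxy)-1-methoxy-1,3-bis(trimethylsilyloxy)buta-1,3-diene A1 with 4-bromobut-3-yn-2-one A2, followed by aromatization with loss of the acetal alkoxy group, giving acetophenone A3.
- For: the orientation is fixed by the polarity of diene A1 and ynone A2, the pieces are small and acyclic, and this cycloaddition type is better precedented than the key step chosen here.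
- Against: O1 is absent from A3. The bromine at C8a must later be replaced by oxygen in a metal-catalysed aryl C–O coupling at a doubly ortho-substituted, electron-rich carbon. O5 and O7 both emerge free in A3, so O7 is distinguished only by the chelation of O5–H. C3, C2 and ring B still have to be attached by acylation after the ring is made. A1 is a moisture-sensitive ketene acetal and A2 is a labile electrophile.
- Comparison: it is stronger on precedent. The chosen route offers instead O1 already in place, O7 uniquely free, and the full C4–C3–C2–ring B arm present when ring A forms.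

**Alternative 2:** The cut is O1–C8a, with ring A bought as an arene that lacks oxygen at C8a. Diketone A4 would be oxidised with a mild oxidant to o-quinone A5, whose enol oxygen adds 1,4 to C8a and closes ring C; tautomerization gives flavone A6.
- For: it is the shortest path to the flavone core, since ring A is never built and the carbon skeleton comes from classical Claisen chemistry. On step count to the core it beats the chosen route.
- Against: A5 has other electrophilic sites (C8, C7). A6 is itself a 5,6-catechol that the same oxidant can take further. Above all, A6 has O5 and O6 free and O7 blocked, the reverse of what this target needs: either the chelated O5–H and O6–H must be protected before O7 is released, or O7 must be sulfated beside a free O6–H.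
- Comparison: the chosen route gives up the short core synthesis and gets the O7-free, O5/O6-benzylated pattern by construction.

**Alternative 3:** The cut is C4a–C5, with ring C made first. Pyranone keto ester A7 would be treated with a chelating alkoxide base so that its extended enolate attacks the ester carbon C5 from C4a; enolization gives flavone A8.
- For: it mirrors polyketide folding, and A8 has O6 benzylated with O5–H chelated, so O7 could be sulfated directly and the benzyl groups removed. That is a two-step endgame, shorter than the six steps that follow the key step here, and the O7 differentiation is equally reliable.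
- Against: C4a of a 4-pyranone is a weak nucleophile, 4-pyranones are opened by alkoxides, and the α-benzyloxy tricarbonyl chain of A7 has other outlets (O-acylation, aldol closure on the ketone, loss of benzyloxide). A7 itself needs a multistep chain extension.
- Comparison: it is stronger on endgame economy. The chosen route places its risk in a neutral, thermal pericyclic cascade whose orientation follows from polarity, and it distinguishes all four ring A oxygens by different groups, not by chelation alone.

Key step: step 8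

Remark on the chemistry: the target is drawn as the free hydrogen sulfate. It is assumed that this acidic form is generated only in the last operation and kept cold; before that the sulfate is carried as its sodium salt. The carbinol carbon is racemic throughout (7, 8, 10, 11, 16 and 18 are diastereomer mixtures) and is erased in step 10.

## Route

Step 1
Reactants: 1 squaric acid
Product: 2 3,4-bis(benzyloxy)cyclobut-3-ene-1,2-dione (dibenzyl squarate)
Conditions: BnOH (2.5 equiv), toluene, reflux, Dean–Stark
Reagents that add atoms: benzyl alcohol, OCc1ccccc1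
Why: Azeotropic Fischer-type esterification; squaric acid is a strong vinylogous diacid that esterifies on boiling with an alcohol while water is removed, and benzyl is chosen because the ester oxygen that survives becomes O5 and must fall to hydrogenolysis.

Step 2
Reactants: 3 3,4-bis(benzyloxy)benzaldehyde
Product: 4 1-[3,4-bis(benzyloxy)phenyl]prop-2-yn-1-ol (racemic)
Conditions: HC≡CMgBr, THF, 0 °C; aq. NH4Cl
Reagents that add atoms: ethynylmagnesium bromide, C#C[Mg]Br
Why: Grignard 1,2-addition of an acetylide to an aromatic aldehyde; the carbinol forms as a racemate, which does not matter because this carbon becomes sp2 C2 in step 10.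

Step 3
Reactants: 4 1-[3,4-bis(benzyloxy)phenyl]prop-2-yn-1-ol (racemic)
Product: 5 {1-[3,4-bis(benzyloxy)phenyl]prop-2-yn-1-yloxy}(tert-butyl)dimethylsilane (racemic)
Conditions: TBSCl, imidazole, DMF, rt
Reagents that add atoms: tert-butyldimethylsilyl chloride, CC(C)(C)[Si](C)(C)Cl
Why: Standard imidazole-promoted silylation; it leaves the alkyne C–H as the only acidic site for step 4 and keeps this oxygen from being benzylated in step 6.

Step 4
Reactants: 5 {1-[3,4-bis(benzyloxy)phenyl]prop-2-yn-1-yloxy}(tert-butyl)dimethylsilane (racemic); 2 3,4-bis(benzyloxy)cyclobut-3-ene-1,2-dione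
Product: 9 3-(benzyloxy)-4-{3-[3,4-bis(benzyloxy)phenyl]-3-(tert-butyldimethylsilyloxy)prop-1-yn-1-yl}cyclobut-3-ene-1,2-dione (racemic), via lithium acetylide 6 (not isolated), via lithium alkoxide adduct 7 (not isolated), via tertiary trifluoroacetate 8 (not isolated)
Conditions: n-BuLi, THF, −78 °C; 2, −78 °C; (CF3CO)2O, −78 → 0 °C; aq. NH4Cl
Reagents that add atoms: water, O
Why: 1,2-Addition of an alkynyllithium to one carbonyl of a dialkyl squarate, then the usual anhydride-triggered rearrangement: the tertiary alkoxide is trifluoroacetylated, ionises to a benzyloxy-stabilised cyclobutenyl cation, and hydrolysis on work-up expels one benzyloxy group. This sets the C4a–alkyne bond and leaves the benzyloxy group that becomes O5.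

Step 5
Reactants: 9 3-(benzyloxy)-4-{3-[3,4-bis(benzyloxy)phenyl]-3-(tert-butyldimethylsilyloxy)prop-1-yn-1-yl}cyclobut-3-ene-1,2-dione (racemic)
Product: 10 3-(benzyloxy)-2-{3-[3,4-bis(benzyloxy)phenyl]-3-(tert-butyldimethylsilyloxy)prop-1-yn-1-yl}-4-hydroxycyclobut-2-en-1-one (racemic diastereomer mixture)
Conditions: LiAlH(OtBu)3 (1.1 equiv), THF, −78 → −40 °C; aq. NH4Cl
Reagents that add atoms: none
Why: Regioselective hydride 1,2-reduction; in 3-alkoxy-4-substituted cyclobutenediones the carbonyl next to the alkoxy-bearing carbon is ketone-like and more electrophilic (the other is a vinylogous ester), and the bulky hydride should attack it once. The new stereocentre (future C6) forms without control and is erased on aromatization in step 8.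

Step 6
Reactants: 10 3-(benzyloxy)-2-{3-[3,4-bis(benzyloxy)phenyl]-3-(tert-butyldimethylsilyloxy)prop-1-yn-1-yl}-4-hydroxycyclobut-2-en-1-one (racemic diastereomer mixture)
Product: 11 3,4-bis(benzyloxy)-2-{3-[3,4-bis(benzyloxy)phenyl]-3-(tert-butyldimethylsilyloxy)prop-1-yn-1-yl}cyclobut-2-en-1-one (racemic diastereomer mixture)
Conditions: BnBr, Ag2O, 4 Å MS, CH2Cl2, rt, dark
Reagents that add atoms: benzyl bromide, BrCc1ccccc1
Why: Ag2O-promoted Williamson-type O-alkylation under non-basic conditions, the protocol used for base-sensitive 4-hydroxycyclobutenones; the ether oxygen becomes O6, and a benzyl group there cannot migrate to O7 later.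

Step 7
Reactants: 12 ethyl dibromoacetate
Product: 14 (triisopropylsilyloxy)acetylene, via lithium ethynolate 13 (not isolated)
Conditions: t-BuLi (4 equiv), THF, −78 → 0 °C; TIPSCl, −78 °C → rt; pentane, filtration, distillation
Reagents that add atoms: triisopropylsilyl chloride, CC(C)[Si](Cl)(C(C)C)C(C)C
Why: Ynolate formation from an α,α-dibromo ester by two successive bromine–lithium exchanges and loss of ethoxide from the ester dianion; the bulky silyl chloride should silylate the oxygen end, giving the ynol ether and not the C-silyl ketene.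

Step 8
Reactants: 11 3,4-bis(benzyloxy)-2-{3-[3,4-bis(benzyloxy)phenyl]-3-(tert-butyldimethylsilyloxy)prop-1-yn-1-yl}cyclobut-2-en-1-one (racemic diastereomer mixture); 14 (triisopropylsilyloxy)acetylene
Product: 19 2,3-bis(benzyloxy)-4-{3-[3,4-bis(benzyloxy)phenyl]-3-(tert-butyldimethylsilyloxy)prop-1-yn-1-yl}-5-(triisopropylsilyloxy)phenol (racemic), via vinylketene 15 (not isolated), via vinylcyclobutenone 16 (not isolated), via dienylketene 17 (not isolated), via cyclohexadienone 18 (not isolated)
Conditions: 14 (2.5 equiv), degassed toluene (0.1 M), 80 → 110 °C, sealed vessel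
Reagents that add atoms: none
Why: Proposed new method: heating 11 should cause 4π electrocyclic opening (C4 benzyloxy group turning outward) to vinylketene 15, whose electrophilic carbonyl carbon bonds to the nucleophilic CH terminus of 14 while its α-carbon bonds to the siloxy carbon in a (2+2) cycloaddition that gives 16 and forms C7–C8 and C4a–C8a. 16 should open again to dienylketene 17, which closes ring A by thermal disrotatory 6π electrocyclization (C6–C7) to 18, and enolization gives 19. The closest known reaction is the Danheiser benzannulation of cyclobutenones with siloxyalkynes to monosilylated resorcinols; not shown so far is a cyclobutenone with oxygen at C3 and C4 and an alkynyl group at C2. Ring A is thus closed by electrocyclization of a ketene-terminated triene, not by a polar cyclization, and the four-membered ring formed on the way is opened again. No stereocentre is created in 19: the sp3 ring carbons of 11, 16 and 18 become aromatic, and the carbinol carbon stays racemic. Two selectivities are needed: the orientation of the (2+2) step, secured by the polarity of ketene and ynol ether, and inward rotation of the dialkoxyvinyl arm and not the alkynyl arm when 16 opens, which should be secured because the opening is reversible and the vinyl-inward isomer 17 has the faster, aromatizing 6π exit. The ketene oxygen thereby becomes the lone free hydroxyl O7 and the ynol oxygen the silylated O1 with C8–H between them, while O5 and O6 arrive benzylated.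

Step 9
Reactants: 19 2,3-bis(benzyloxy)-4-{3-[3,4-bis(benzyloxy)phenyl]-3-(tert-butyldimethylsilyloxy)prop-1-yn-1-yl}-5-(triisopropylsilyloxy)phenol (racemic)
Product: 20 2,3-bis(benzyloxy)-4-{3-[3,4-bis(benzyloxy)phenyl]-3-hydroxyprop-1-yn-1-yl}-5-(triisopropylsilyloxy)phenol (racemic)
Conditions: aq. HF (48%), MeCN, 0 °C
Reagents that add atoms: none
Why: Acid-type desilylation; under aqueous HF a secondary alkyl tert-butyldimethylsilyl ether should cleave much faster than a hindered aryl triisopropylsilyl ether, so O1 stays protected. Any ionisation of the carbinol in this aqueous medium only returns the alcohol or leads on to 21.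

Step 10
Reactants: 20 2,3-bis(benzyloxy)-4-{3-[3,4-bis(benzyloxy)phenyl]-3-hydroxyprop-1-yn-1-yl}-5-(triisopropylsilyloxy)phenol (racemic)
Product: 21 (2E)-1-[2,3-bis(benzyloxy)-4-hydroxy-6-(triisopropylsilyloxy)phenyl]-3-[3,4-bis(benzyloxy)phenyl]prop-2-en-1-one
Conditions: Ph3PAuNTf2 (2 mol %), MeOH (1 equiv), toluene, rt
Reagents that add atoms: none
Why: Meyer–Schuster rearrangement catalysed by a cationic monovalent gold complex; oxygen is transposed from C2 to the alkyne carbon on ring A (C4), and tautomerization gives the conjugated ketone with the thermodynamically favoured E-alkene. Because O1 is silylated it cannot add to the activated alkyne to form a benzofuran.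

Step 11
Reactants: 21 (2E)-1-[2,3-bis(benzyloxy)-4-hydroxy-6-(triisopropylsilyloxy)phenyl]-3-[3,4-bis(benzyloxy)phenyl]prop-2-en-1-one
Product: 22 (2E)-1-[2,3-bis(benzyloxy)-4,6-dihydroxyphenyl]-3-[3,4-bis(benzyloxy)phenyl]prop-2-en-1-one
Conditions: Bu4NF, AcOH, THF, 0 °C
Reagents that add atoms: none
Why: Fluoride cleavage of the aryl silyl ether, buffered with AcOH to keep the phenoxide concentration low; any flavanone 23 formed by early ring closure is a competent substrate for step 12.

Step 12
Reactants: 22 (2E)-1-[2,3-bis(benzyloxy)-4,6-dihydroxyphenyl]-3-[3,4-bis(benzyloxy)phenyl]prop-2-en-1-one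
Product: 24 5,6-bis(benzyloxy)-2-[3,4-bis(benzyloxy)phenyl]-7-hydroxy-4H-chromen-4-one, via flavanone 23 (not isolated)
Conditions: I2 (10 mol %), DMSO, 120 °C
Reagents that add atoms: none
Why: Iodine-catalysed oxidative cyclization of a 2′-hydroxychalcone; O1 adds to C2 (6-endo-trig oxa-Michael) to give flavanone 23, which is iodinated at C3 and loses HI. DMSO reoxidises HI, so only catalytic iodine is present.

Step 13
Reactants: 24 5,6-bis(benzyloxy)-2-[3,4-bis(benzyloxy)phenyl]-7-hydroxy-4H-chromen-4-one
Product: 25 sodium 5,6-bis(benzyloxy)-2-[3,4-bis(benzyloxy)phenyl]-4-oxo-4H-chromen-7-yl sulfate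
Conditions: SO3·pyridine (3 equiv), pyridine, 40 °C; aq. NaHCO3
Reagents that add atoms: sulfur trioxide–pyridine complex, O=S(=O)([O-])[n+]1ccccc1; sodium hydrogencarbonate, [Na+].OC(=O)[O-]
Why: O-Sulfation of a phenol with an amine–SO3 complex; 24 has a single hydroxyl, so no selectivity is asked of the reagent. The sodium salt is isolated so that no pyridinium ion inhibits the catalyst of step 14.

Step 14
Reactants: 25 sodium 5,6-bis(benzyloxy)-2-[3,4-bis(benzyloxy)phenyl]-4-oxo-4H-chromen-7-yl sulfate
Product: 26 6-hydroxyluteolin 7-sulfate, 2-(3,4-dihydroxyphenyl)-5,6-dihydroxy-4-oxo-4H-chromen-7-yl hydrogen sulfate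
Conditions: H2 (1 atm), 10% Pd/C, THF/MeOH, rt; HCl (1.0 equiv), H2O, 0 °C; C18 desalting, lyophilisation
Reagents that add atoms: none
Why: Hydrogenolysis of the four benzyl ethers over Pd/C under neutral conditions, which aryl sulfate salts and the flavone C2=C3 bond should tolerate. One equivalent of HCl in the cold then gives the hydrogen sulfate form, which is desalted and freeze-dried at once under exclusion of air.

## Compound list

1 | squaric acid (3,4-dihydroxycyclobut-3-ene-1,2-dione) | O=C1C(O)=C(O)C1=O | starting material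
2 | 3,4-bis(benzyloxy)cyclobut-3-ene-1,2-dione (dibenzyl squarate) | O=C1C(=O)C(OCc2ccccc2)=C1OCc1ccccc1 | intermediate
3 | 3,4-bis(benzyloxy)benzaldehyde | O=Cc1ccc(OCc2ccccc2)c(OCc2ccccc2)c1 | starting material
4 | 1-[3,4-bis(benzyloxy)phenyl]prop-2-yn-1-ol (racemic) | C#CC(O)c1ccc(OCc2ccccc2)c(OCc2ccccc2)c1 | intermediate
5 | {1-[3,4-bis(benzyloxy)phenyl]prop-2-yn-1-yloxy}(tert-butyl)dimethylsilane (racemic) | C#CC(O[Si](C)(C)C(C)(C)C)c1ccc(OCc2ccccc2)c(OCc2ccccc2)c1 | intermediate
6 | {3-[3,4-bis(benzyloxy)phenyl]-3-(tert-butyldimethylsilyloxy)prop-1-yn-1-yl}lithium (racemic) | [Li]C#CC(O[Si](C)(C)C(C)(C)C)c1ccc(OCc2ccccc2)c(OCc2ccccc2)c1 | intermediate (not isolated)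
7 | lithium 2,3-bis(benzyloxy)-1-{3-[3,4-bis(benzyloxy)phenyl]-3-(tert-butyldimethylsilyloxy)prop-1-yn-1-yl}-4-oxocyclobut-2-en-1-olate (diastereomer mixture) | [Li+].[O-]C1(C#CC(O[Si](C)(C)C(C)(C)C)c2ccc(OCc3ccccc3)c(OCc3ccccc3)c2)C(OCc2ccccc2)=C(OCc2ccccc2)C1=O | intermediate (not isolated)
8 | 2,3-bis(benzyloxy)-1-{3-[3,4-bis(benzyloxy)phenyl]-3-(tert-butyldimethylsilyloxy)prop-1-yn-1-yl}-4-oxocyclobut-2-en-1-yl trifluoroacetate (diastereomer mixture) | O=C1C(OCc2ccccc2)=C(OCc2ccccc2)C1(OC(=O)C(F)(F)F)C#CC(O[Si](C)(C)C(C)(C)C)c1ccc(OCc2ccccc2)c(OCc2ccccc2)c1 | intermediate (not isolated)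
9 | 3-(benzyloxy)-4-{3-[3,4-bis(benzyloxy)phenyl]-3-(tert-butyldimethylsilyloxy)prop-1-yn-1-yl}cyclobut-3-ene-1,2-dione (racemic) | O=C1C(=O)C(C#CC(O[Si](C)(C)C(C)(C)C)c2ccc(OCc3ccccc3)c(OCc3ccccc3)c2)=C1OCc1ccccc1 | intermediate
10 | 3-(benzyloxy)-2-{3-[3,4-bis(benzyloxy)phenyl]-3-(tert-butyldimethylsilyloxy)prop-1-yn-1-yl}-4-hydroxycyclobut-2-en-1-one (racemic, diastereomer mixture) | O=C1C(C#CC(O[Si](C)(C)C(C)(C)C)c2ccc(OCc3ccccc3)c(OCc3ccccc3)c2)=C(OCc2ccccc2)C1O | intermediate
11 | 3,4-bis(benzyloxy)-2-{3-[3,4-bis(benzyloxy)phenyl]-3-(tert-butyldimethylsilyloxy)prop-1-yn-1-yl}cyclobut-2-en-1-one (racemic, diastereomer mixture) | O=C1C(C#CC(O[Si](C)(C)C(C)(C)C)c2ccc(OCc3ccccc3)c(OCc3ccccc3)c2)=C(OCc2ccccc2)C1OCc1ccccc1 | intermediate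
12 | ethyl dibromoacetate | CCOC(=O)C(Br)Br | starting material
13 | lithium ethynolate | [Li+].[O-]C#C | intermediate (not isolated)
14 | (triisopropylsilyloxy)acetylene | C#CO[Si](C(C)C)(C(C)C)C(C)C | intermediate
15 | 3,4-bis(benzyloxy)-2-{3-[3,4-bis(benzyloxy)phenyl]-3-(tert-butyldimethylsilyloxy)prop-1-yn-1-yl}buta-1,3-dien-1-one, terminal benzyloxy group trans to C2 (racemic) | O=C=C(C#CC(O[Si](C)(C)C(C)(C)C)c1ccc(OCc2ccccc2)c(OCc2ccccc2)c1)/C(OCc1ccccc1)=C/OCc1ccccc1 | intermediate (not isolated)
16 | 4-[1,2-bis(benzyloxy)ethenyl]-4-{3-[3,4-bis(benzyloxy)phenyl]-3-(tert-butyldimethylsilyloxy)prop-1-yn-1-yl}-3-(triisopropylsilyloxy)cyclobut-2-en-1-one (diastereomer mixture) | O=C1C=C(O[Si](C(C)C)(C(C)C)C(C)C)C1(C#CC(O[Si](C)(C)C(C)(C)C)c1ccc(OCc2ccccc2)c(OCc2ccccc2)c1)/C(OCc1ccccc1)=C/OCc1ccccc1 | intermediate (not isolated)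
17 | 5,6-bis(benzyloxy)-4-{3-[3,4-bis(benzyloxy)phenyl]-3-(tert-butyldimethylsilyloxy)prop-1-yn-1-yl}-3-(triisopropylsilyloxy)hexa-1,3,5-trien-1-one, ketene and dialkoxyvinyl arm cis (racemic) | O=C=C/C(O[Si](C(C)C)(C(C)C)C(C)C)=C(C#CC(O[Si](C)(C)C(C)(C)C)c1ccc(OCc2ccccc2)c(OCc2ccccc2)c1)\C(OCc1ccccc1)=C\OCc1ccccc1 | intermediate (not isolated)
18 | 5,6-bis(benzyloxy)-4-{3-[3,4-bis(benzyloxy)phenyl]-3-(tert-butyldimethylsilyloxy)prop-1-yn-1-yl}-3-(triisopropylsilyloxy)cyclohexa-2,4-dien-1-one (diastereomer mixture) | O=C1C=C(O[Si](C(C)C)(C(C)C)C(C)C)C(C#CC(O[Si](C)(C)C(C)(C)C)c2ccc(OCc3ccccc3)c(OCc3ccccc3)c2)=C(OCc2ccccc2)C1OCc1ccccc1 | intermediate (not isolated)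
19 | 2,3-bis(benzyloxy)-4-{3-[3,4-bis(benzyloxy)phenyl]-3-(tert-butyldimethylsilyloxy)prop-1-yn-1-yl}-5-(triisopropylsilyloxy)phenol (racemic) | Oc1cc(O[Si](C(C)C)(C(C)C)C(C)C)c(C#CC(O[Si](C)(C)C(C)(C)C)c2ccc(OCc3ccccc3)c(OCc3ccccc3)c2)c(OCc2ccccc2)c1OCc1ccccc1 | intermediate
20 | 2,3-bis(benzyloxy)-4-{3-[3,4-bis(benzyloxy)phenyl]-3-hydroxyprop-1-yn-1-yl}-5-(triisopropylsilyloxy)phenol (racemic) | Oc1cc(O[Si](C(C)C)(C(C)C)C(C)C)c(C#CC(O)c2ccc(OCc3ccccc3)c(OCc3ccccc3)c2)c(OCc2ccccc2)c1OCc1ccccc1 | intermediate
21 | (2E)-1-[2,3-bis(benzyloxy)-4-hydroxy-6-(triisopropylsilyloxy)phenyl]-3-[3,4-bis(benzyloxy)phenyl]prop-2-en-1-one | O=C(/C=C/c1ccc(OCc2ccccc2)c(OCc2ccccc2)c1)c1c(O[Si](C(C)C)(C(C)C)C(C)C)cc(O)c(OCc2ccccc2)c1OCc1ccccc1 | intermediate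
22 | (2E)-1-[2,3-bis(benzyloxy)-4,6-dihydroxyphenyl]-3-[3,4-bis(benzyloxy)phenyl]prop-2-en-1-one | O=C(/C=C/c1ccc(OCc2ccccc2)c(OCc2ccccc2)c1)c1c(O)cc(O)c(OCc2ccccc2)c1OCc1ccccc1 | intermediate
23 | 5,6-bis(benzyloxy)-2-[3,4-bis(benzyloxy)phenyl]-7-hydroxy-2,3-dihydro-4H-chromen-4-one (racemic) | O=C1CC(c2ccc(OCc3ccccc3)c(OCc3ccccc3)c2)Oc2cc(O)c(OCc3ccccc3)c(OCc3ccccc3)c21 | intermediate (not isolated)
24 | 5,6-bis(benzyloxy)-2-[3,4-bis(benzyloxy)phenyl]-7-hydroxy-4H-chromen-4-one | O=c1cc(-c2ccc(OCc3ccccc3)c(OCc3ccccc3)c2)oc2cc(O)c(OCc3ccccc3)c(OCc3ccccc3)c12 | intermediate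
25 | sodium 5,6-bis(benzyloxy)-2-[3,4-bis(benzyloxy)phenyl]-4-oxo-4H-chromen-7-yl sulfate | O=c1cc(-c2ccc(OCc3ccccc3)c(OCc3ccccc3)c2)oc2cc(OS(=O)(=O)[O-])c(OCc3ccccc3)c(OCc3ccccc3)c12.[Na+] | intermediate
26 | 6-hydroxyluteolin 7-sulfate, 2-(3,4-dihydroxyphenyl)-5,6-dihydroxy-4-oxo-4H-chromen-7-yl hydrogen sulfate | O=c1cc(-c2ccc(O)c(O)c2)oc2cc(OS(=O)(=O)O)c(O)c(O)c12 | target

## Step count and least certain steps

Total: 14 steps. Longest linear sequence: 12 steps (3 → 26 through steps 2–6 and 8–14).

**Step 8 (key step, proposed new method).**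
- Risk: when 16 opens, the alkynyl arm may rotate inward instead of the dialkoxyvinyl arm, and the resulting enyne–ketene may cyclize to a diradical before it can re-close. The electron-rich ketene 15 may also add to 14 too slowly and dimerise, or be captured by the phenol already formed.
- Fallback (known chemistry), from 9, back at 22: ring A is made by the thermal ring expansion of a 4-alkenylcyclobutenone (Moore rearrangement), with the roles of O1 and O7 exchanged. 1-(Methoxymethoxy)vinyllithium (methoxymethyl vinyl ether, s-BuLi, THF, −78 °C) should add to the carbonyl of 9 that hydride attacks in step 5, giving 3-(benzyloxy)-2-{3-[3,4-bis(benzyloxy)phenyl]-3-(tert-butyldimethylsilyloxy)prop-1-yn-1-yl}-4-hydroxy-4-[1-(methoxymethoxy)ethenyl]cyclobut-2-en-1-one F1. Ag2O/BnBr converts it into the 4-benzyloxy ether 3,4-bis(benzyloxy)-2-{3-[3,4-bis(benzyloxy)phenyl]-3-(tert-butyldimethylsilyloxy)prop-1-yn-1-yl}-4-[1-(methoxymethoxy)ethenyl]cyclobut-2-en-1-one F2. In refluxing toluene F2 should open with the benzyloxy group outward and the alkenyl group inward, and 6π closure with enolization gives 3,4-bis(benzyloxy)-2-{3-[3,4-bis(benzyloxy)phenyl]-3-(tert-butyldimethylsilyloxy)prop-1-yn-1-yl}-5-(methoxymethoxy)phenol F3, whose free hydroxyl is O1 and whose acetal oxygen is O7. Aqueous HCl in MeOH/THF at 40–50 °C should then remove the silyl and methoxymethyl groups and bring about the acid-catalysed Meyer–Schuster shift in one pot, giving 22 (any 23 formed is carried into step 12).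

**Step 7.**
- Risk: deprotonation of 12 at its acidic C–H may compete with bromine–lithium exchange and lead to a doubly metalated ynolate, and the small parent ynol ether may be lost on isolation through volatility or hydrolysis.
- Fallback: this one does not set out from a numbered compound. It replaces 12 by commercial 3-phenylisoxazole and comes back at 13. n-BuLi in THF at −78 °C gives 5-lithio-3-phenylisoxazole F4, which fragments on warming to benzonitrile and 13; silylation with TIPSCl follows as in step 7.

**Step 9.**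
- Risk: partial loss of the aryl silyl ether, or ionisation of the doubly activated carbinol followed by intermolecular arylation at the nucleophilic C8 of another molecule.
- Fallback, from 19, back at 22: Bu4NF/AcOH in THF at 0 °C removes both silyl groups to give 4-{3-[3,4-bis(benzyloxy)phenyl]-3-hydroxyprop-1-yn-1-yl}-5,6-bis(benzyloxy)benzene-1,3-diol F5. p-TsOH·H2O in aqueous dioxane should then effect a Brønsted-acid Meyer–Schuster shift, under which a free ortho-hydroxyl does not add to the alkyne as it would under gold catalysis.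

**Step 10.**
- Risk: slow attack of the oxygen nucleophile at the alkyne carbon flanked by two ortho substituents, with cation-mediated oligomerisation through C8 taking over.
- Fallback, from 20, back at 22: Ac2O/pyridine gives 4-{3-(acetyloxy)-3-[3,4-bis(benzyloxy)phenyl]prop-1-yn-1-yl}-2,3-bis(benzyloxy)-5-(triisopropylsilyloxy)phenyl acetate F6. Ph3PAuNTf2 in wet butan-2-one should induce a 1,3-acyloxy shift, which delivers the oxygen intramolecularly to the hindered carbon, to give the allenyl acetate 4-{1-(acetyloxy)-3-[3,4-bis(benzyloxy)phenyl]propa-1,2-dien-1-yl}-2,3-bis(benzyloxy)-5-(triisopropylsilyloxy)phenyl acetate F7. Hydrolysis in the same pot gives 2,3-bis(benzyloxy)-4-{(2E)-3-[3,4-bis(benzyloxy)phenyl]prop-2-enoyl}-5-(triisopropylsilyloxy)phenyl acetate F8. Bu4NF in wet THF then removes the silyl group and the aryl acetate. The O7 acetate also damps the nucleophilicity of ring A during the rearrangement.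

**Step 12.**
- Risk: electrophilic iodination of ring A at C8, which lies between two oxygens and next to the free O7–H, and HI-mediated loss of the O5 benzyl group.
- Fallback, from 22, back at 24: ring closure and dehydrogenation are separated. NaOAc in refluxing EtOH gives flavanone 23, which is isolated and dehydrogenated with Pd(O2CCF3)2 (5 mol %) under O2 in DMSO/AcOH at 80 °C. This is an enolate/β-hydride elimination with divalent palladium, and no halogen electrophile is present. No new compound arises.

## Further compounds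

F1 | step 8 | 3-(benzyloxy)-2-{3-[3,4-bis(benzyloxy)phenyl]-3-(tert-butyldimethylsilyloxy)prop-1-yn-1-yl}-4-hydroxy-4-[1-(methoxymethoxy)ethenyl]cyclobut-2-en-1-one (diastereomer mixture) | O=C1C(C#CC(O[Si](C)(C)C(C)(C)C)c2ccc(OCc3ccccc3)c(OCc3ccccc3)c2)=C(OCc2ccccc2)C1(O)C(=C)OCOC
F2 | step 8 | 3,4-bis(benzyloxy)-2-{3-[3,4-bis(benzyloxy)phenyl]-3-(tert-butyldimethylsilyloxy)prop-1-yn-1-yl}-4-[1-(methoxymethoxy)ethenyl]cyclobut-2-en-1-one (diastereomer mixture) | O=C1C(C#CC(O[Si](C)(C)C(C)(C)C)c2ccc(OCc3ccccc3)c(OCc3ccccc3)c2)=C(OCc2ccccc2)C1(OCc1ccccc1)C(=C)OCOC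
F3 | step 8 | 3,4-bis(benzyloxy)-2-{3-[3,4-bis(benzyloxy)phenyl]-3-(tert-butyldimethylsilyloxy)prop-1-yn-1-yl}-5-(methoxymethoxy)phenol (racemic) | Oc1cc(OCOC)c(OCc2ccccc2)c(OCc2ccccc2)c1C#CC(O[Si](C)(C)C(C)(C)C)c1ccc(OCc2ccccc2)c(OCc2ccccc2)c1
F4 | step 7 | 5-lithio-3-phenylisoxazole | [Li]c1cc(-c2ccccc2)no1
F5 | step 9 | 4-{3-[3,4-bis(benzyloxy)phenyl]-3-hydroxyprop-1-yn-1-yl}-5,6-bis(benzyloxy)benzene-1,3-diol (racemic) | Oc1cc(O)c(C#CC(O)c2ccc(OCc3ccccc3)c(OCc3ccccc3)c2)c(OCc2ccccc2)c1OCc1ccccc1
F6 | step 10 | 4-{3-(acetyloxy)-3-[3,4-bis(benzyloxy)phenyl]prop-1-yn-1-yl}-2,3-bis(benzyloxy)-5-(triisopropylsilyloxy)phenyl acetate (racemic) | CC(=O)Oc1cc(O[Si](C(C)C)(C(C)C)C(C)C)c(C#CC(OC(C)=O)c2ccc(OCc3ccccc3)c(OCc3ccccc3)c2)c(OCc2ccccc2)c1OCc1ccccc1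
F7 | step 10 | 4-{1-(acetyloxy)-3-[3,4-bis(benzyloxy)phenyl]propa-1,2-dien-1-yl}-2,3-bis(benzyloxy)-5-(triisopropylsilyloxy)phenyl acetate (racemic) | CC(=O)OC(=C=Cc1ccc(OCc2ccccc2)c(OCc2ccccc2)c1)c1c(O[Si](C(C)C)(C(C)C)C(C)C)cc(OC(C)=O)c(OCc2ccccc2)c1OCc1ccccc1
F8 | step 10 | 2,3-bis(benzyloxy)-4-{(2E)-3-[3,4-bis(benzyloxy)phenyl]prop-2-enoyl}-5-(triisopropylsilyloxy)phenyl acetate | CC(=O)Oc1cc(O[Si](C(C)C)(C(C)C)C(C)C)c(C(=O)/C=C/c2ccc(OCc3ccccc3)c(OCc3ccccc3)c2)c(OCc2ccccc2)c1OCc1ccccc1
F0 | step 12 | none | none
A1 | alternative 1 | 2-(benzyloxy)-1-methoxy-1,3-bis(trimethylsilyloxy)buta-1,3-diene | COC(O[Si](C)(C)C)=C(OCc1ccccc1)C(=C)O[Si](C)(C)C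
A2 | alternative 1 | 4-bromobut-3-yn-2-one | CC(=O)C#CBr
A3 | alternative 1 | 1-[5-(benzyloxy)-2-bromo-4,6-dihydroxyphenyl]ethan-1-one | CC(=O)c1c(Br)cc(O)c(OCc2ccccc2)c1O
A4 | alternative 2 | 1-[3,4-bis(benzyloxy)phenyl]-3-[2,3-dihydroxy-4-(methoxymethoxy)phenyl]propane-1,3-dione | O=C(CC(=O)c1ccc(OCOC)c(O)c1O)c1ccc(OCc2ccccc2)c(OCc2ccccc2)c1
A5 | alternative 2 | 1-[3,4-bis(benzyloxy)phenyl]-3-[4-(methoxymethoxy)-5,6-dioxocyclohexa-1,3-dien-1-yl]propane-1,3-dione | O=C(CC(=O)C1=CC=C(OCOC)C(=O)C1=O)c1ccc(OCc2ccccc2)c(OCc2ccccc2)c1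
A6 | alternative 2 | 2-[3,4-bis(benzyloxy)phenyl]-5,6-dihydroxy-7-(methoxymethoxy)-4H-chromen-4-one | O=c1cc(-c2ccc(OCc3ccccc3)c(OCc3ccccc3)c2)oc2cc(OCOC)c(O)c(O)c12
A7 | alternative 3 | methyl 2-(benzyloxy)-4-{6-[3,4-bis(benzyloxy)phenyl]-4-oxo-4H-pyran-2-yl}-3-oxobutanoate (racemic) | COC(=O)C(OCc1ccccc1)C(=O)Cc1cc(=O)cc(-c2ccc(OCc3ccccc3)c(OCc3ccccc3)c2)o1
A8 | alternative 3 | 6-(benzyloxy)-2-[3,4-bis(benzyloxy)phenyl]-5,7-dihydroxy-4H-chromen-4-one | O=c1cc(-c2ccc(OCc3ccccc3)c(OCc3ccccc3)c2)oc2cc(O)c(OCc3ccccc3)c(O)c12
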